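**Retrosynthetic overview**
1. 30 ⇐ 28: the dihydrofuran is closed last, by 5-endo iodoetherification of the C13 vinyl/CH2OH pair and E2 loss of HI.
2. 28 ⇐ bis-epoxide 27 in one zerovalent-palladium relay (key step): a Payne shift turns the 8α,9α-epoxide into the 8β,17-epoxide and frees the 9α-alkoxide, which closes the oxolane on a π-allyl at C13 (sets C8, C9, C13).
3. 27 ⇐ exo-methylene ketone 19 + diene bromide 21: C9–C11 bond by organocerium addition, oxidative 1,3-transposition, double epoxidation.
4. 19 ⇐ tricyclic lactone 14: ring A is closed by bridging alkylation of a δ-lactone enolate (fixes C4); C6 is inverted through the ketone.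
5. Ring B ⇐ (S)-4-benzyloxycyclohexenone 4: Baylis–Hillman C20, ester-enolate Michael (C5) then allylation (C10), lactonisation. Ring order: B, δ-lactone, A, oxirane plus oxolane together, dihydrofuran.

Assumption: ring positions of all intermediates carry labdane numbers (C1–C20) and α/β face labels; compounds 1, 7, 20 and all reagents are bought.

**Step 1**
Reactants: 1 1,4-dioxaspiro[4.5]dec-6-en-8-one
Product: 2 (S)-1,4-dioxaspiro[4.5]dec-6-en-8-ol
Conditions: (R)-2-methyl-CBS-oxazaborolidine (10 mol%), catecholborane, toluene, −78 °C; aqueous work-up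
Reagents that add atoms: none
Why: Corey–Bakshi–Shibata reduction, in which the enone double bond acts as the large group so that the (R)-oxazaborolidine is expected to give the S carbinol (future C6), the centre that steers all later ones.

**Step 2**
Reactants: 2 (S)-1,4-dioxaspiro[4.5]dec-6-en-8-ol
Product: 3 (S)-8-(benzyloxy)-1,4-dioxaspiro[4.5]dec-6-ene
Conditions: NaH, BnBr, Bu4NI (cat.), THF, 0 °C to rt
Reagents that add atoms: benzyl bromide, BrCc1ccccc1
Why: Williamson etherification of the alkoxide, which does not touch the stereocentre.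

**Step 3**
Reactants: 3 (S)-8-(benzyloxy)-1,4-dioxaspiro[4.5]dec-6-ene
Product: 4 (S)-4-(benzyloxy)cyclohex-2-en-1-one
Conditions: PPTS (cat.), acetone/H2O 10:1, 50 °C
Reagents that add atoms: water, O
Why: acid-catalysed acetal hydrolysis unmasks the ketone (future C9) in conjugation with the alkene and leaves the benzyloxy-bearing carbon untouched.

**Step 4**
Reactants: 4 (S)-4-(benzyloxy)cyclohex-2-en-1-one
Product: 5 (S)-4-(benzyloxy)-2-(hydroxymethyl)cyclohex-2-en-1-one
Conditions: 37% aq. CH2O, DMAP (0.3 equiv), THF/H2O, rt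
Reagents that add atoms: formaldehyde, C=O
Why: Morita–Baylis–Hillman hydroxymethylation at the enone α-carbon installs C20 on the future C10 without creating a stereocentre.

**Step 5**
Reactants: 5 (S)-4-(benzyloxy)-2-(hydroxymethyl)cyclohex-2-en-1-one
Product: 6 (S)-4-(benzyloxy)-2-{[(tert-butyldimethylsilyl)oxy]methyl}cyclohex-2-en-1-one
Conditions: TBSCl, imidazole, DMF, rt
Reagents that add atoms: tert-butyldimethylsilyl chloride, CC(C)(C)[Si](C)(C)Cl
Why: standard silylation of the primary alcohol so that it survives the enolate chemistry.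

**Step 6**
Reactants: 6 (S)-4-(benzyloxy)-2-{[(tert-butyldimethylsilyl)oxy]methyl}cyclohex-2-en-1-one; 7 methyl propanoate
Product: 10 methyl 2-[(1S,2S,6S)-6-(benzyloxy)-2-{[(tert-butyldimethylsilyl)oxy]methyl}-3-oxo-2-(prop-2-en-1-yl)cyclohexyl]propanoate (propanoate C2 epimers), via lithium ester enolate 8 (not isolated), via lithium ketone enolate 9 (not isolated)
Conditions: LiN(i-Pr)2 (commercial solution, 1.1 equiv), 7, THF, −78 °C; add 6 and DMPU, −78 to −40 °C; then allyl iodide, −78 to 0 °C
Reagents that add atoms: allyl iodide, C=CCI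
Why: Michael addition of the ester enolate anti to the benzyloxy group sets C5, and the regiodefined ketone enolate is then C-allylated trans to the new C5 arm, which sets the quaternary C10 with its CH2OTBS cis to the propanoate arm (the propanoate α-centre is erased in step 10).

**Step 7**
Reactants: 10 methyl 2-[(1S,2S,6S)-6-(benzyloxy)-2-{[(tert-butyldimethylsilyl)oxy]methyl}-3-oxo-2-(prop-2-en-1-yl)cyclohexyl]propanoate
Product: 11 cis-fused δ-lactone (4aS,5S,8aS)-8a-allyl-5-(benzyloxy)-4-methyloctahydroisochromene-3,8-dione (C4 epimers)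
Conditions: 48% aq. HF, MeCN, 0 to 40 °C
Reagents that add atoms: none
Why: desilylation followed by acid-catalysed lactonisation of the C20 hydroxyl onto the cis-disposed methyl ester gives the 19,20-δ-lactone.

**Step 8**
Reactants: 11 cis-fused δ-lactone with C10 allyl group
Product: 12 (4aS,5S,8aS)-5-(benzyloxy)-8a-(3-bromopropyl)-4-methyloctahydroisochromene-3,8-dione (C4 epimers)
Conditions: HBr (gas), AIBN (cat.), hexane/CH2Cl2, hν, 0 °C
Reagents that add atoms: hydrogen bromide, Br
Why: radical-chain (Kharasch) anti-Markovnikov hydrobromination of the terminal alkene gives the primary bromide C3–Br.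

**Step 9**
Reactants: 12 bromide
Product: 13 (4aS,5S,8aS)-5-(benzyloxy)-8a-(3-bromopropyl)-8-[(tert-butyldimethylsilyl)oxy]-4-methyl-1,4,4a,5,6,8a-hexahydro-3H-isochromen-3-one (C4 epimers)
Conditions: TBSOTf, Et3N, CH2Cl2, −78 to 0 °C
Reagents that add atoms: tert-butyldimethylsilyl triflate, CC(C)(C)[Si](C)(C)OS(=O)(=O)C(F)(F)F
Why: soft enolisation, possible only toward C8 because C10 is quaternary, masks the ketone as the C8=C9 silyl enol ether before the strong base of step 10.

**Step 10**
Reactants: 13 silyl enol ether bromide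
Product: 14 tricyclic lactone (4S,5R,6S,10S)-6α-(benzyloxy)-9-[(tert-butyldimethylsilyl)oxy]-4α-methyl-trans-decal-8-ene with the δ-lactone C19(=O)–O–C20 bridging C4β and C10β
Conditions: LiN(i-Pr)2 (1.2 equiv), THF/DMPU, −78 to 0 °C, 0.01 M
Reagents that add atoms: none
Why: intramolecular 6-exo-tet alkylation of the δ-lactone enolate closes ring A, and because the C3–C4 bond can only form on the face carrying the C10 chain, the bicyclo[3.3.1] frame forces C19 β and the methyl α at C4 from either C4 epimer.

**Step 11**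
Reactants: 14 tricyclic lactone with 6α-OBn
Product: 15 6α-hydroxy tricyclic lactone (4S,5R,6S,10S)
Conditions: H2 (1 atm), 10% Pd on carbon, EtOAc, rt
Reagents that add atoms: none
Why: hydrogenolysis of the benzyl ether, under which the hindered trisubstituted silyl enol ether is not reduced.

**Step 12**
Reactants: 15 6α-hydroxy tricyclic lactone
Product: 16 6-oxo tricyclic lactone (4S,5R,10S)
Conditions: Dess–Martin periodinane, pyridine, CH2Cl2, 0 °C to rt
Reagents that add atoms: none
Why: mild buffered oxidation to the C6 ketone, with the trans ring fusion (H5 α) expected to be the stable arrangement next to the two quaternary carbons.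

**Step 13**
Reactants: 16 6-oxo tricyclic lactone
Product: 17 6β-hydroxy tricyclic lactone (4S,5R,6R,10S)
Conditions: NaBH4, MeOH/CH2Cl2, −40 to −20 °C; pH 7 buffer
Reagents that add atoms: none
Why: hydride attacks from the open α face because the β face of C6 is screened by the axial C19/C20 lactone bridge, giving the axial 6β-alcohol, and the cold protic medium with neutral quench keeps this alcohol from attacking the lactone.

**Step 14**
Reactants: 17 6β-hydroxy tricyclic lactone
Product: 18 6β-acetoxy tricyclic lactone (4S,5R,6R,10S)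
Conditions: Ac2O, DMAP (cat.), pyridine, CH2Cl2, 0 °C to rt
Reagents that add atoms: acetic anhydride, CC(=O)OC(C)=O
Why: DMAP-catalysed acetylation of the hindered axial alcohol, done at once so that trans-lactonisation to the 19,6-lactone is blocked for the rest of the route.

**Step 15**
Reactants: 18 6β-acetoxy tricyclic lactone
Product: 19 (4S,5R,6R,10S)-6β-acetoxy-8-methylidene-9-oxo tricyclic lactone (exocyclic C8=C17 enone)
Conditions: paraformaldehyde, N-methylanilinium trifluoroacetate, wet THF, 65 °C
Reagents that add atoms: formaldehyde (as paraformaldehyde), C=O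
Why: the acid cleaves the silyl enol ether and the ketone then undergoes Mannich condensation and β-elimination (Gras α-methylenation) at C8, its only enolisable position, which brings in C17.

**Step 16**
Reactants: 20 4-bromobut-1-yne
Product: 21 5-bromo-3-methylidenepent-1-ene
Conditions: ethylene (1 atm), second-generation Grubbs catalyst (3 mol%), CH2Cl2, rt
Reagents that add atoms: ethylene, C=C
Why: cross enyne metathesis of a terminal alkyne with ethylene gives the 2-substituted buta-1,3-diene (C11–C16 of the side chain).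

**Step 17**
Reactants: 19 exo-methylene ketone; 21 5-bromo-3-methylidenepent-1-ene
Product: 24 tertiary allylic alcohol 6β-acetoxy-9β-hydroxy-8-methylidene-9α-(3-methylidenepent-4-en-1-yl) tricyclic lactone (9S), via Grignard reagent 22 (not isolated), via organocerium reagent 23 (not isolated)
Conditions: Mg, THF, rt; CeCl3 (anhydrous, 1.5 equiv), THF, −78 °C; then 19, −78 °C; H2O
Reagents that add atoms: none
Why: organocerium 1,2-addition to the hindered, non-enolisable enone avoids 1,4-addition and attack on acetate or lactone, and the α-face attack (anti to C20) gives a C9 centre that is erased in step 18.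

**Step 18**
Reactants: 24 tertiary allylic alcohol
Product: 25 enal (4S,5R,6R,10R)-6β-acetoxy-17-oxolabda-8,13(16),14-trien-19,20-olide
Conditions: [C5H5NH][CrO3Cl] (pyridinium chlorochromate, 2.5 equiv), 4 Å sieves, CH2Cl2, rt
Reagents that add atoms: none
Why: Babler–Dauben oxidative transposition, in which the tertiary allylic chromate ester shifts [3,3] to C17 and is oxidised, giving the tetrasubstituted C8=C9 alkene with the side chain on C9.

**Step 19**
Reactants: 25 enal
Product: 26 allylic alcohol (4S,5R,6R,10R)-6β-acetoxy-17-hydroxylabda-8,13(16),14-trien-19,20-olide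
Conditions: NaBH4, CeCl3·7H2O, MeOH, −40 °C
Reagents that add atoms: none
Why: Luche 1,2-reduction of the enal leaves the diene, acetate and lactone alone.

**Step 20**
Reactants: 26 allylic alcohol
Product: 27 bis-epoxide 6β-acetoxy-8α,9α:13,16-diepoxy-17-hydroxylabd-14-en-19,20-olide (8S,9S; C13 epimers)
Conditions: mCPBA (2.3 equiv), NaHCO3, CH2Cl2, −20 to 0 °C
Reagents that add atoms: mCPBA, OOC(=O)c1cccc(Cl)c1
Why: Prilezhaev epoxidation attacks the tetrasubstituted C8=C9 bond from the α face (the β face is blocked by axial C20 and the 6β-acetate) and, of the diene, the more electron-rich 1,1-disubstituted C13=C16 bond, giving the 2-vinyloxirane as both C13 epimers, which converge in step 21.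

**Step 21**
Reactants: 27 bis-epoxide
Product: 28 (13R)-6β-acetoxy-8β,17:9α,13-diepoxy-16-hydroxylabd-14-en-19,20-olide
Conditions: Pd2(dba)3·CHCl3 (2.5 mol%), DACH-phenyl Trost ligand (7.5 mol%, antipode chosen for the 13R configuration), degassed THF, rt, 0.01 M
Reagents that add atoms: none
Why: Proposed new method: zerovalent palladium opens the vinyl epoxide reversibly to a π-allyl complex whose alkoxide deprotonates the C17 hydroxyl, the C17 alkoxide then attacks C8 from the β face (Payne rearrangement, inversion at C8) to give the 8β,17-epoxide and the 9α-alkoxide, and only this alkoxide can reach the π-allyl carbon C13 through a five-membered ring (the C17 alkoxide would need a seven-membered one), so the unfavourable Payne equilibrium is drained while the chiral diphosphine sets C13 through π–σ–π equilibration of both epoxide epimers; the closest known reactions are the base-induced Payne rearrangement and the Trost palladium-catalysed asymmetric addition of alcohols to vinyl epoxides, and the ligand antipode giving 13R is fixed by one pilot run.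

**Step 22**
Reactants: 28 vinyl carbinol
Product: 29 6β-acetoxy-8β,17:9α,13:15,16-triepoxy-14-iodolabdan-19,20-olide (C14 epimers)
Conditions: N-iodosuccinimide, NaHCO3, MeCN, −20 to 0 °C, dark
Reagents that add atoms: N-iodosuccinimide, O=C1CCC(=O)N1I
Why: 5-endo-trig iodoetherification, in which the C16 hydroxyl opens the iodonium ion at the terminal C15 because the internal carbon is deactivated by the adjacent C13–O bond and a four-membered ring is disfavoured.

**Step 23**
Reactants: 29 iodo ether
Product: 30 target, (4S,5R,6R,8R,9S,10S,13R)-6-acetoxy-8,17:9,13:15,16-triepoxylabd-14-en-19,20-olide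
Conditions: DBU, toluene, 90 °C
Reagents that add atoms: none
Why: anti E2 elimination of HI can only use a C15 hydrogen because C13 is quaternary, so the C14=C15 enol ether forms regiospecifically from either C14 epimer under non-nucleophilic conditions that spare acetate, lactone and epoxide.

**Compound list**
1 | 1,4-dioxaspiro[4.5]dec-6-en-8-one | O=C1C=CC2(CC1)OCCO2 | starting material
2 | (S)-1,4-dioxaspiro[4.5]dec-6-en-8-ol | O[C@@H]1C=CC2(CC1)OCCO2 | intermediate
3 | (S)-8-(benzyloxy)-1,4-dioxaspiro[4.5]dec-6-ene | c1ccccc1CO[C@@H]1C=CC2(CC1)OCCO2 | intermediate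
4 | (S)-4-(benzyloxy)cyclohex-2-en-1-one | c1ccccc1CO[C@@H]1C=CC(=O)CC1 | intermediate
5 | (S)-4-(benzyloxy)-2-(hydroxymethyl)cyclohex-2-en-1-one | c1ccccc1CO[C@@H]1C=C(CO)C(=O)CC1 | intermediate
6 | (S)-4-(benzyloxy)-2-{[(tert-butyldimethylsilyl)oxy]methyl}cyclohex-2-en-1-one | c1ccccc1CO[C@@H]1C=C(CO[Si](C)(C)C(C)(C)C)C(=O)CC1 | intermediate
7 | methyl propanoate | CCC(=O)OC | starting material
8 | lithium 1-methoxyprop-1-en-1-olate (ester enolate of 7) | [Li+].CC=C([O-])OC | intermediate
9 | lithium enolate of the 1,4-adduct (C9–OLi, C9=C10–CH2OTBS, 5β-CH(CH3)CO2CH3, 6α-OBn) | [Li+].c1ccccc1CO[C@@H]1[C@@H](C(C)C(=O)OC)C(CO[Si](C)(C)C(C)(C)C)=C([O-])CC1 | intermediate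
10 | methyl 2-[(1S,2S,6S)-6-(benzyloxy)-2-{[(tert-butyldimethylsilyl)oxy]methyl}-3-oxo-2-(prop-2-en-1-yl)cyclohexyl]propanoate (propanoate C2 epimers) | c1ccccc1CO[C@@H]1[C@@H](C(C)C(=O)OC)[C@@](CC=C)(CO[Si](C)(C)C(C)(C)C)C(=O)CC1 | intermediate
11 | (4aS,5S,8aS)-8a-allyl-5-(benzyloxy)-4-methyloctahydroisochromene-3,8-dione, cis-fused δ-lactone (C4 epimers) | c1ccccc1CO[C@@H]1[C@H]2C(C)C(=O)OC[C@@]2(CC=C)C(=O)CC1 | intermediate
12 | (4aS,5S,8aS)-5-(benzyloxy)-8a-(3-bromopropyl)-4-methyloctahydroisochromene-3,8-dione (C4 epimers) | c1ccccc1CO[C@@H]1[C@H]2C(C)C(=O)OC[C@@]2(CCCBr)C(=O)CC1 | intermediate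
13 | (4aS,5S,8aS)-5-(benzyloxy)-8a-(3-bromopropyl)-8-[(tert-butyldimethylsilyl)oxy]-4-methyl-1,4,4a,5,6,8a-hexahydro-3H-isochromen-3-one (C4 epimers) | c1ccccc1CO[C@@H]1[C@H]2C(C)C(=O)OC[C@@]2(CCCBr)C(O[Si](C)(C)C(C)(C)C)=CC1 | intermediate
14 | (4S,5R,6S,10S)-6α-(benzyloxy)-9-[(tert-butyldimethylsilyl)oxy]-4α-methyl-trans-decal-8-ene 19,20-lactone (C19(=O)–O–C20 bridging C4β and C10β) | c1ccccc1CO[C@H]1CC=C(O[Si](C)(C)C(C)(C)C)[C@]23CCC[C@](C)(C(=O)OC2)[C@H]13 | intermediate
15 | 6α-hydroxy analogue of 14 (4S,5R,6S,10S) | O[C@H]1CC=C(O[Si](C)(C)C(C)(C)C)[C@]23CCC[C@](C)(C(=O)OC2)[C@H]13 | intermediate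
16 | 6-oxo analogue (4S,5R,10S) | O=C1CC=C(O[Si](C)(C)C(C)(C)C)[C@]23CCC[C@](C)(C(=O)OC2)[C@H]13 | intermediate
17 | 6β-hydroxy analogue (4S,5R,6R,10S) | O[C@@H]1CC=C(O[Si](C)(C)C(C)(C)C)[C@]23CCC[C@](C)(C(=O)OC2)[C@H]13 | intermediate
18 | 6β-acetoxy analogue (4S,5R,6R,10S) | CC(=O)O[C@@H]1CC=C(O[Si](C)(C)C(C)(C)C)[C@]23CCC[C@](C)(C(=O)OC2)[C@H]13 | intermediate
19 | (4S,5R,6R,10S)-6β-acetoxy-8-methylidene-9-oxo tricyclic 19,20-lactone | CC(=O)O[C@@H]1CC(=C)C(=O)[C@]23CCC[C@](C)(C(=O)OC2)[C@H]13 | intermediate
20 | 4-bromobut-1-yne | BrCCC#C | starting material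
21 | 5-bromo-3-methylidenepent-1-ene | BrCCC(=C)C=C | intermediate
22 | (3-methylidenepent-4-en-1-yl)magnesium bromide | Br[Mg]CCC(=C)C=C | intermediate
23 | dichloro(3-methylidenepent-4-en-1-yl)cerium | Cl[Ce](Cl)CCC(=C)C=C | intermediate
24 | (4S,5R,6R,9S,10S)-6β-acetoxy-9β-hydroxy-8-methylidene-9α-(3-methylidenepent-4-en-1-yl) tricyclic 19,20-lactone | CC(=O)O[C@@H]1CC(=C)[C@@](O)(CCC(=C)C=C)[C@]23CCC[C@](C)(C(=O)OC2)[C@H]13 | intermediate
25 | (4S,5R,6R,10R)-6β-acetoxy-17-oxolabda-8,13(16),14-trien-19,20-olide | CC(=O)O[C@@H]1CC(C=O)=C(CCC(=C)C=C)[C@]23CCC[C@](C)(C(=O)OC2)[C@H]13 | intermediate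
26 | (4S,5R,6R,10R)-6β-acetoxy-17-hydroxylabda-8,13(16),14-trien-19,20-olide | CC(=O)O[C@@H]1CC(CO)=C(CCC(=C)C=C)[C@]23CCC[C@](C)(C(=O)OC2)[C@H]13 | intermediate
27 | 6β-acetoxy-8α,9α:13,16-diepoxy-17-hydroxylabd-14-en-19,20-olide (8S,9S; C13 epimers) | CC(=O)O[C@@H]1C[C@@]2(CO)O[C@@]2(CCC4(C=C)CO4)[C@]23CCC[C@](C)(C(=O)OC2)[C@H]13 | intermediate
28 | (13R)-6β-acetoxy-8β,17:9α,13-diepoxy-16-hydroxylabd-14-en-19,20-olide | CC(=O)O[C@@H]1C[C@@]2(CO2)[C@]2(CC[C@@](C=C)(CO)O2)[C@]23CCC[C@](C)(C(=O)OC2)[C@H]13 | intermediate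
29 | 6β-acetoxy-8β,17:9α,13:15,16-triepoxy-14-iodolabdan-19,20-olide (C14 epimers; C13 as in 28) | CC(=O)O[C@@H]1C[C@@]2(CO2)[C@]2(CC[C@]3(C(I)COC3)O2)[C@]23CCC[C@](C)(C(=O)OC2)[C@H]13 | intermediate
30 | (4S,5R,6R,8R,9S,10S,13R)-6-acetoxy-8,17:9,13:15,16-triepoxylabd-14-en-19,20-olide (6β-OAc, 8β,17-epoxide, 9α,13-ether) | CC(=O)O[C@@H]1C[C@@]2(CO2)[C@]2(CC[C@]3(C=COC3)O2)[C@]23CCC[C@](C)(C(=O)OC2)[C@H]13 | target

**Totals**
Total step count: 23. Longest linear sequence: 22 steps (steps 1–15, then 17–23); step 16 is the one-step side branch.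

**Three steps most likely to fail**

Step 21 (palladium relay). The Payne shift may be too slow, or the primary C17 alkoxide may intercept the π-allyl complex first. The fallback sets out from 27 and returns at 28, and takes the relay apart. Compound 27 is stirred with catalytic KOt-Bu in t-BuOH/THF at 0 °C, so that the Payne equilibrium is established on its own. The rearranged tertiary alcohol, 6β-acetoxy-8β,17:13,16-diepoxy-9α-hydroxylabd-14-en-19,20-olide F1, is separated by chromatography and unchanged 27 is recycled. F1, which has no competing primary hydroxyl, is then closed to 28 by an ordinary Tsuji–Trost etherification with Pd2(dba)3·CHCl3 and the same Trost ligand, in whichever antipode leads to 13R.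

Step 6 (one-pot Michael addition and allylation). The lithium ester enolate may add 1,2, or the β-silyloxy ketone enolate may eliminate before it is allylated.

Step 22 (5-endo iodoetherification). The iodonium ion may be opened at the wrong carbon, or the later E2 toward the oxygen-bearing carbon may be sluggish. The fallback sets out from 28 and returns at 30, bypassing 29 and step 23. Reversible, thermodynamically controlled 5-endo selenoetherification (PhSeCl, pyridine, CH2Cl2, −78 °C) gives the 14-phenylselanyl oxolane F2. Oxidation with NaIO4/NaHCO3 in aqueous THF and syn-elimination of the selenoxide, which can only use a C15 hydrogen, gives 30 directly.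

**Further compounds**
F1 | step 21 | 6β-acetoxy-8β,17:13,16-diepoxy-9α-hydroxylabd-14-en-19,20-olide (C13 epimers) | CC(=O)O[C@@H]1C[C@@]2(CO2)[C@](O)(CCC4(C=C)CO4)[C@]23CCC[C@](C)(C(=O)OC2)[C@H]13
F2 | step 22 | 6β-acetoxy-8β,17:9α,13:15,16-triepoxy-14-(phenylselanyl)labdan-19,20-olide (C14 epimers) | CC(=O)O[C@@H]1C[C@@]2(CO2)[C@]2(CC[C@]3(C([Se]c4ccccc4)COC3)O2)[C@]23CCC[C@](C)(C(=O)OC2)[C@H]13
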